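**Plan**
1. The target is epicatechin-(4β→8)-epigallocatechin 3-O-gallate-(4β→8)-epicatechin-(4β→8)-catechin (units 1 to 4 from the top; ring A = benzo ring, ring B = pendant aryl, ring C = pyran). The retrosynthesis cuts the three C4–C8 interflavan bonds; units 1, 2 and 4 go back to (−)-epicatechin, (−)-epigallocatechin plus gallic acid, and (+)-catechin as benzyl ethers.
2. Unit 3 is cut further: its ring C and its C4–C8 bond to unit 4 go back together to a trans-2-aryl-2,3-dihydrobenzofuran-3-carbaldehyde, itself made by rhodium-carbenoid C–H insertion.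
3. Feature used: in unit 3, C4 is benzylic to ring A with O1, 5-O and 7-O ortho/para, C3 carries oxygen, and C2 carries O1 and an aryl group. C3 can therefore enter as an oxocarbenium carbon outside a five-membered ring, C2 can migrate to it, and the C4 cation left behind is captured by C8 of unit 4.
4. Forward order: five-membered ring → ring C of unit 3 together with the unit 3–unit 4 bond (key step) → unit 2 onto C8 of unit 3 → unit 1 onto C8 of unit 2 → hydrogenolysis of all benzyl ethers.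
5. Stereochemistry: C2 of unit 3 from the chiral dirhodium catalyst, C3 from the bridged transition state of the shift, each C4 from attack anti to the 3-oxygen substituent (4β); all other centres from the chiral pool.

Key step: step 7

Assumption: Rh2(PTTL)4 is used as the enantiomer that delivers the (2S) insertion product.
Remark: 1, 5 and 25 are taken as purchasable benzyl-protected building blocks.

**Route**

Step 1
Reactants: 1 3,5-bis(benzyloxy)phenol; 2 oxalyl chloride
Product: 3 4,6-bis(benzyloxy)-1-benzofuran-2,3-dione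
Conditions: (COCl)2 (1.2 equiv), Et2O, 0 °C to reflux
Reagents that add atoms: oxalyl chloride, O=C(Cl)C(Cl)=O
Why: O-acylation of the phenol followed by intramolecular Friedel–Crafts acylation at the ortho carbon, which is activated by three oxygen substituents, should close the dione without a Lewis acid and puts the future C3 carbon next to the future O1.

Step 2
Reactants: 3; 4 methanol; 5 3,4-bis(benzyloxy)benzyl chloride
Product: 7 methyl 2-{2,4-bis(benzyloxy)-6-[(3,4-bis(benzyloxy)benzyl)oxy]phenyl}-2-oxoacetate, via phenol keto ester 6 (not isolated)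
Conditions: K2CO3, MeOH, 0 °C to rt; evaporate; then 5, K2CO3, tetrabutylammonium iodide (cat.), DMF, 50 °C
Reagents that add atoms: methanol, CO; 3,4-bis(benzyloxy)benzyl chloride, ClCc1ccc(OCc9ccccc9)c(OCc9ccccc9)c1
Why: Methoxide opens the aryl keto lactone to the methyl ester and frees a single phenoxide, which is O-alkylated by the benzylic chloride (Williamson ether synthesis), so the ether that will deliver ring B sits unambiguously ortho to the keto ester.

Step 3
Reactants: 7; 8 4-methylbenzenesulfonohydrazide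
Product: 10 methyl 2-{2,4-bis(benzyloxy)-6-[(3,4-bis(benzyloxy)benzyl)oxy]phenyl}-2-diazoacetate, via tosylhydrazone 9 (not isolated)
Conditions: TsNHNH2, MeOH, 60 °C; then DBU, CH2Cl2, 0 °C to rt
Reagents that add atoms: 4-methylbenzenesulfonohydrazide, Cc1ccc(cc1)S(=O)(=O)NN
Why: Condensation to the tosylhydrazone and base-induced loss of sulfinate (Bamford–Stevens reaction) is the standard way from an aryl glyoxylate to the donor–acceptor aryl diazoacetate.

Step 4
Reactants: 10
Product: 11 methyl (2S,3R)-4,6-bis(benzyloxy)-2-[3,4-bis(benzyloxy)phenyl]-2,3-dihydro-1-benzofuran-3-carboxylate (2,3-cis)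
Conditions: Rh2(PTTL)4 (dirhodium tetrakis[N-phthaloyl-tert-leucinate], 1 mol %, using the enantiomer that gives 2S), toluene, −60 °C
Reagents that add atoms: none
Why: The donor–acceptor rhodium carbenoid inserts into a benzylic C–H bond of the ortho ether through a five-membered transition state (intramolecular carbenoid C–H insertion) to give the cis-2-aryl ester; the chiral carboxylate ligands set C2, and the more electron-rich 3,4-bis(benzyloxy)benzylic C–H bonds should react in preference to those of the neighbouring benzyl ether.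

Step 5
Reactants: 11
Product: 13 (2S,3S)-4,6-bis(benzyloxy)-2-[3,4-bis(benzyloxy)phenyl]-2,3-dihydro-1-benzofuran-3-carbaldehyde (2,3-trans), via cis aldehyde 12 (not isolated)
Conditions: i-Bu2AlH (1.1 equiv), CH2Cl2, −78 °C; aq. KNaC4H4O6; then DBU (0.2 equiv), CH2Cl2, rt
Reagents that add atoms: none
Why: The tetrahedral aluminium hemiacetal survives at −78 °C and gives the aldehyde on hydrolysis (partial ester reduction), and the acidic proton alpha to the formyl group then allows base equilibration to the more stable 2,3-trans isomer while C2 is untouched.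

Step 6
Reactants: 14 (+)-catechin; 15 benzyl bromide
Product: 16 (2R,3S)-5,7-bis(benzyloxy)-2-[3,4-bis(benzyloxy)phenyl]chroman-3-ol (5,7,3',4'-tetra-O-benzylcatechin)
Conditions: BnBr (4.4 equiv), K2CO3, DMF, 0 °C to rt, argon
Reagents that add atoms: benzyl bromide, BrCc1ccccc1
Why: Phenoxide O-alkylation (Williamson ether synthesis) protects the four phenols and leaves the far less acidic secondary 3-hydroxyl free.

Step 7
Reactants: 13; 17 benzyloxytrimethylsilane; 16
Product: 20 3,5,7,3',4'-penta-O-benzylepicatechin-(4β→8)-5,7,3',4'-tetra-O-benzylcatechin, via dibenzyl acetal 18 (not isolated), via 4-benzyloxyflavan 19 (not isolated)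
Conditions: 17 (2.2 equiv), Me3SiOTf (0.1 equiv), CH2Cl2, −78 °C; −78 to −40 °C; then 16 (3 equiv), Me3SiOTf (0.2 equiv), −78 °C; Et3N
Reagents that add atoms: benzyloxytrimethylsilane, C[Si](C)(C)OCc1ccccc1
Why: Proposed new method: Me3SiOTf first converts the aldehyde with BnOSiMe3 into the dibenzyl acetal 18 and then ionises it to a benzyloxycarbenium ion on the exocyclic carbon; the ring bond from C3 to C2 of the dihydrobenzofuran, whose C2 carries the ring oxygen and an electron-rich aryl group, then migrates suprafacially to this carbon (1,2-shift, five- to six-membered ring), because the charge so arrives on the old C3, now C4 of the new pyran ring, where it is benzylic to ring A and delocalised onto O1 and the 5- and 7-benzyloxy groups, and this cation is held reversibly as the 4-benzyl ether 19 before C8 of the catechin nucleophile 16 captures it for good. The closest known reaction types are the acid-induced aldehyde-to-ketone (retro-pinacol) rearrangement and Wagner–Meerwein ring expansions of cycloalkylcarbinyl cations for the shift, and the Lewis-acid Friedel–Crafts coupling of 4-alkoxyflavans with flavan-3-ols for the capture. The pyran ring is closed by the 1,2-shift itself, that is by making the C2–C3 bond while the old ring C–C bond to C2 breaks (in the stepwise limit a 6-endo Prins closure of an aryloxycarbenium ion onto the enol ether), and no new C–O bond is formed. C2 migrates with retention and so keeps the configuration set in step 4; C3 is set in the bridged transition state, where the benzyloxy group takes the open exo side and the hydrogen lies under the ring next to the 4-benzyloxy group, which from the 2,3-trans aldehyde places 3-OBn cis to the 2-aryl group; C4 is set by attack of 16 anti to the 3-benzyloxy group (4β), the rule for epicatechin-type C4 cations. The step needs the C2 shift to beat 1,2-hydride shift, proton loss and direct arylation of the oxocarbenium ion: C2 is an alpha-aryloxy benzylic carbon of high migratory aptitude, the lone pairs of the ring oxygen are held away from the antiperiplanar position so that a Grob fragmentation that would racemise C2 is disfavoured, no base is present, and the arene is added only after the ring expansion; C8 and not C6 of 16 should react, as usual for benzylated catechin.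

Step 8
Reactants: 21 (−)-epigallocatechin; 15 benzyl bromide
Product: 22 (2R,3R)-5,7-bis(benzyloxy)-2-[3,4,5-tris(benzyloxy)phenyl]chroman-3-ol (penta-O-benzylepigallocatechin)
Conditions: BnBr (5.5 equiv), K2CO3, DMF, rt, argon
Reagents that add atoms: benzyl bromide, BrCc1ccccc1
Why: Williamson O-benzylation of the five phenols under exclusion of air (the pyrogallol ring is oxidation-sensitive) leaves the 3-hydroxyl free.

Step 9
Reactants: 22; 23 2-ethoxyethanol
Product: 24 (2R,3R,4S)-5,7-bis(benzyloxy)-4-(2-ethoxyethoxy)-2-[3,4,5-tris(benzyloxy)phenyl]chroman-3-ol (4β ether)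
Conditions: DDQ (2 equiv), 2-ethoxyethanol (10 equiv), CH2Cl2, rt
Reagents that add atoms: 2-ethoxyethanol, CCOCCO
Why: DDQ abstracts hydride from C4, which is benzylic to the trioxygenated ring A (benzylic C–H oxidation), and the alcohol adds to the cation anti to the 3-hydroxyl to give the 4β ether that later serves as leaving group.

Step 10
Reactants: 24; 25 3,4,5-tris(benzyloxy)benzoic acid
Product: 26 (2R,3R,4S)-5,7-bis(benzyloxy)-4-(2-ethoxyethoxy)-2-[3,4,5-tris(benzyloxy)phenyl]chroman-3-yl 3,4,5-tris(benzyloxy)benzoate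
Conditions: 25, DCC, DMAP, CH2Cl2, rt
Reagents that add atoms: 3,4,5-tris(benzyloxy)benzoic acid, OC(=O)c1cc(OCc9ccccc9)c(OCc9ccccc9)c(OCc9ccccc9)c1
Why: Carbodiimide activation with DMAP (Steglich esterification) acylates the hindered 3-hydroxyl under neutral conditions that leave the C4 ether untouched, so the gallate is in place before any coupling.

Step 11
Reactants: 26; 20
Product: 27 penta-O-benzylepigallocatechin 3-O-[tri-O-benzylgallate]-(4β→8)-3,5,7,3',4'-penta-O-benzylepicatechin-(4β→8)-5,7,3',4'-tetra-O-benzylcatechin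
Conditions: 20 (1.5 equiv), Me3SiOTf (0.3 equiv), CH2Cl2, −78 to −40 °C; Et3N
Reagents that add atoms: none
Why: The Lewis acid ionises the 4-alkoxy group, the 3-O-acyl group shields the alpha face through a dioxolenium ion, and C8 of the upper unit of the dimer, its most nucleophilic free position, attacks from the beta face (Friedel–Crafts alkylation as used for procyanidins), which sets the new C4 as 4β.

Step 12
Reactants: 28 (−)-epicatechin; 15 benzyl bromide
Product: 29 (2R,3R)-5,7-bis(benzyloxy)-2-[3,4-bis(benzyloxy)phenyl]chroman-3-ol (5,7,3',4'-tetra-O-benzylepicatechin)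
Conditions: BnBr (4.4 equiv), K2CO3, DMF, 0 °C to rt, argon
Reagents that add atoms: benzyl bromide, BrCc1ccccc1
Why: Williamson O-benzylation of the four phenols, as in step 6.

Step 13
Reactants: 29; 23 2-ethoxyethanol
Product: 30 (2R,3R,4S)-5,7-bis(benzyloxy)-2-[3,4-bis(benzyloxy)phenyl]-4-(2-ethoxyethoxy)chroman-3-ol (4β ether)
Conditions: DDQ (2 equiv), 2-ethoxyethanol (10 equiv), CH2Cl2, rt
Reagents that add atoms: 2-ethoxyethanol, CCOCCO
Why: Benzylic C–H oxidation at C4 by DDQ with capture of the cation by the alcohol anti to the 3-hydroxyl, as in step 9.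

Step 14
Reactants: 30; 27
Product: 31 fully benzylated tetramer: 5,7,3',4'-tetra-O-benzylepicatechin-(4β→8)-penta-O-benzylepigallocatechin 3-O-[tri-O-benzylgallate]-(4β→8)-3,5,7,3',4'-penta-O-benzylepicatechin-(4β→8)-5,7,3',4'-tetra-O-benzylcatechin
Conditions: 27 (1.2 equiv), Me3SiOTf (0.3 equiv), CH2Cl2, −78 °C; Et3N
Reagents that add atoms: none
Why: The same Lewis-acid Friedel–Crafts coupling: the epicatechin C4 cation is attacked anti to its 3-oxygen (4β) by C8 of the top unit of the trimer, the least hindered and most electron-rich free position.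

Step 15
Reactants: 31
Product: 32 epicatechin-(4β→8)-epigallocatechin 3-O-gallate-(4β→8)-epicatechin-(4β→8)-catechin (target)
Conditions: H2 (1 atm), Pd(OH)2/C, THF/MeOH/H2O, rt; filtration, lyophilisation
Reagents that add atoms: none
Why: Hydrogenolysis over Pd(OH)2/C should cleave all twenty-one benzyl ethers, while the gallate ester, the interflavan C–C bonds and the pyran C–O bonds are inert under these neutral conditions.

**Compound list**
1 | 3,5-bis(benzyloxy)phenol | Oc1cc(OCc9ccccc9)cc(OCc9ccccc9)c1 | starting material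
2 | oxalyl chloride | O=C(Cl)C(Cl)=O | starting material
3 | 4,6-bis(benzyloxy)-1-benzofuran-2,3-dione | O=C1Oc2cc(OCc9ccccc9)cc(OCc9ccccc9)c2C1=O | intermediate
4 | methanol | CO | starting material
5 | 3,4-bis(benzyloxy)benzyl chloride | ClCc1ccc(OCc9ccccc9)c(OCc9ccccc9)c1 | starting material
6 | methyl 2-[2,4-bis(benzyloxy)-6-hydroxyphenyl]-2-oxoacetate (phenol keto ester) | COC(=O)C(=O)c1c(O)cc(OCc9ccccc9)cc1OCc9ccccc9 | intermediate
7 | methyl 2-{2,4-bis(benzyloxy)-6-[(3,4-bis(benzyloxy)benzyl)oxy]phenyl}-2-oxoacetate | COC(=O)C(=O)c1c(OCc2ccc(OCc9ccccc9)c(OCc9ccccc9)c2)cc(OCc9ccccc9)cc1OCc9ccccc9 | intermediate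
8 | 4-methylbenzenesulfonohydrazide | Cc1ccc(cc1)S(=O)(=O)NN | starting material
9 | tosylhydrazone of 7 | COC(=O)C(=NNS(=O)(=O)c1ccc(C)cc1)c1c(OCc2ccc(OCc9ccccc9)c(OCc9ccccc9)c2)cc(OCc9ccccc9)cc1OCc9ccccc9 | intermediate
10 | methyl 2-{2,4-bis(benzyloxy)-6-[(3,4-bis(benzyloxy)benzyl)oxy]phenyl}-2-diazoacetate | COC(=O)C(=[N+]=[N-])c1c(OCc2ccc(OCc9ccccc9)c(OCc9ccccc9)c2)cc(OCc9ccccc9)cc1OCc9ccccc9 | intermediate
11 | methyl (2S,3R)-4,6-bis(benzyloxy)-2-[3,4-bis(benzyloxy)phenyl]-2,3-dihydro-1-benzofuran-3-carboxylate (cis) | COC(=O)[C@@H]1c2c(OCc9ccccc9)cc(OCc9ccccc9)cc2O[C@@H]1c1ccc(OCc9ccccc9)c(OCc9ccccc9)c1 | intermediate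
12 | (2S,3R)-4,6-bis(benzyloxy)-2-[3,4-bis(benzyloxy)phenyl]-2,3-dihydro-1-benzofuran-3-carbaldehyde (cis) | O=C[C@@H]1c2c(OCc9ccccc9)cc(OCc9ccccc9)cc2O[C@@H]1c1ccc(OCc9ccccc9)c(OCc9ccccc9)c1 | intermediate
13 | (2S,3S)-4,6-bis(benzyloxy)-2-[3,4-bis(benzyloxy)phenyl]-2,3-dihydro-1-benzofuran-3-carbaldehyde (trans) | O=C[C@H]1c2c(OCc9ccccc9)cc(OCc9ccccc9)cc2O[C@@H]1c1ccc(OCc9ccccc9)c(OCc9ccccc9)c1 | intermediate
14 | (+)-catechin, (2R,3S) | Oc1cc(O)c2c(c1)O[C@H](c1ccc(O)c(O)c1)[C@@H](O)C2 | starting material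
15 | benzyl bromide | BrCc1ccccc1 | starting material
16 | 5,7,3',4'-tetra-O-benzylcatechin, (2R,3S) | c1c(OCc9ccccc9)cc(OCc9ccccc9)c2c1O[C@H](c1ccc(OCc9ccccc9)c(OCc9ccccc9)c1)[C@@H](O)C2 | intermediate
17 | benzyloxytrimethylsilane | C[Si](C)(C)OCc1ccccc1 | starting material
18 | (2S,3S)-4,6-bis(benzyloxy)-2-[3,4-bis(benzyloxy)phenyl]-3-[bis(benzyloxy)methyl]-2,3-dihydro-1-benzofuran (dibenzyl acetal, trans) | c1ccccc1COC(OCc1ccccc1)[C@H]1c2c(OCc9ccccc9)cc(OCc9ccccc9)cc2O[C@@H]1c1ccc(OCc9ccccc9)c(OCc9ccccc9)c1 | intermediate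
19 | (2R,3R,4S)-3,4,5,7-tetrakis(benzyloxy)-2-[3,4-bis(benzyloxy)phenyl]chromane (2,3-cis-3,4-trans; the C4 configuration is of no consequence) | c1c(OCc9ccccc9)cc(OCc9ccccc9)c2c1O[C@H](c1ccc(OCc9ccccc9)c(OCc9ccccc9)c1)[C@H](OCc9ccccc9)[C@H]2OCc9ccccc9 | intermediate
20 | 3,5,7,3',4'-penta-O-benzylepicatechin-(4β→8)-5,7,3',4'-tetra-O-benzylcatechin | c1c(OCc9ccccc9)cc(OCc9ccccc9)c2c1O[C@H](c1ccc(OCc9ccccc9)c(OCc9ccccc9)c1)[C@H](OCc9ccccc9)[C@H]2c1c(OCc9ccccc9)cc(OCc9ccccc9)c2c1O[C@H](c1ccc(OCc9ccccc9)c(OCc9ccccc9)c1)[C@@H](O)C2 | intermediate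
21 | (−)-epigallocatechin, (2R,3R) | Oc1cc(O)c2c(c1)O[C@H](c1cc(O)c(O)c(O)c1)[C@H](O)C2 | starting material
22 | penta-O-benzylepigallocatechin, (2R,3R) | c1c(OCc9ccccc9)cc(OCc9ccccc9)c2c1O[C@H](c1cc(OCc9ccccc9)c(OCc9ccccc9)c(OCc9ccccc9)c1)[C@H](O)C2 | intermediate
23 | 2-ethoxyethanol | CCOCCO | starting material
24 | penta-O-benzyl-4β-(2-ethoxyethoxy)epigallocatechin, (2R,3R,4S) | c1c(OCc9ccccc9)cc(OCc9ccccc9)c2c1O[C@H](c1cc(OCc9ccccc9)c(OCc9ccccc9)c(OCc9ccccc9)c1)[C@H](O)[C@H]2OCCOCC | intermediate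
25 | 3,4,5-tris(benzyloxy)benzoic acid | OC(=O)c1cc(OCc9ccccc9)c(OCc9ccccc9)c(OCc9ccccc9)c1 | starting material
26 | penta-O-benzyl-4β-(2-ethoxyethoxy)epigallocatechin 3-O-[3,4,5-tris(benzyloxy)benzoate] | c1c(OCc9ccccc9)cc(OCc9ccccc9)c2c1O[C@H](c1cc(OCc9ccccc9)c(OCc9ccccc9)c(OCc9ccccc9)c1)[C@H](OC(=O)c1cc(OCc9ccccc9)c(OCc9ccccc9)c(OCc9ccccc9)c1)[C@H]2OCCOCC | intermediate
27 | benzylated trimer (units 2, 3 and 4; free 3-OH on unit 4 only) | O=C(O[C@@H]1[C@@H](c2c(OCc9ccccc9)cc(OCc9ccccc9)c3c2O[C@H](c2ccc(OCc9ccccc9)c(OCc9ccccc9)c2)[C@H](OCc9ccccc9)[C@H]3c2c(OCc9ccccc9)cc(OCc9ccccc9)c3c2O[C@H](c2ccc(OCc9ccccc9)c(OCc9ccccc9)c2)[C@@H](O)C3)c2c(OCc9ccccc9)cc(OCc9ccccc9)cc2O[C@@H]1c1cc(OCc9ccccc9)c(OCc9ccccc9)c(OCc9ccccc9)c1)c1cc(OCc9ccccc9)c(OCc9ccccc9)c(OCc9ccccc9)c1 | intermediate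
28 | (−)-epicatechin, (2R,3R) | Oc1cc(O)c2c(c1)O[C@H](c1ccc(O)c(O)c1)[C@H](O)C2 | starting material
29 | 5,7,3',4'-tetra-O-benzylepicatechin, (2R,3R) | c1c(OCc9ccccc9)cc(OCc9ccccc9)c2c1O[C@H](c1ccc(OCc9ccccc9)c(OCc9ccccc9)c1)[C@H](O)C2 | intermediate
30 | 5,7,3',4'-tetra-O-benzyl-4β-(2-ethoxyethoxy)epicatechin, (2R,3R,4S) | c1c(OCc9ccccc9)cc(OCc9ccccc9)c2c1O[C@H](c1ccc(OCc9ccccc9)c(OCc9ccccc9)c1)[C@H](O)[C@H]2OCCOCC | intermediate
31 | fully benzylated tetramer (free 3-OH on units 1 and 4; 3-O-benzyl on unit 3; tri-O-benzylgallate on unit 2) | O=C(O[C@@H]1[C@@H](c2c(OCc9ccccc9)cc(OCc9ccccc9)c3c2O[C@H](c2ccc(OCc9ccccc9)c(OCc9ccccc9)c2)[C@H](OCc9ccccc9)[C@H]3c2c(OCc9ccccc9)cc(OCc9ccccc9)c3c2O[C@H](c2ccc(OCc9ccccc9)c(OCc9ccccc9)c2)[C@@H](O)C3)c2c(OCc9ccccc9)cc(OCc9ccccc9)c([C@H]3c4c(OCc9ccccc9)cc(OCc9ccccc9)cc4O[C@H](c4ccc(OCc9ccccc9)c(OCc9ccccc9)c4)[C@@H]3O)c2O[C@@H]1c1cc(OCc9ccccc9)c(OCc9ccccc9)c(OCc9ccccc9)c1)c1cc(OCc9ccccc9)c(OCc9ccccc9)c(OCc9ccccc9)c1 | intermediate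
32 | epicatechin-(4β→8)-epigallocatechin 3-O-gallate-(4β→8)-epicatechin-(4β→8)-catechin | O=C(O[C@@H]1[C@@H](c2c(O)cc(O)c3c2O[C@H](c2ccc(O)c(O)c2)[C@H](O)[C@H]3c2c(O)cc(O)c3c2O[C@H](c2ccc(O)c(O)c2)[C@@H](O)C3)c2c(O)cc(O)c([C@H]3c4c(O)cc(O)cc4O[C@H](c4ccc(O)c(O)c4)[C@@H]3O)c2O[C@@H]1c1cc(O)c(O)c(O)c1)c1cc(O)c(O)c(O)c1 | target

**Step count**
Total: 15 steps. Longest linear sequence: 9 steps (1, 2, 3, 4, 5, 7, 11, 14, 15).

**Steps most likely to fail**

1. Step 7 (proposed new method). A 1,2-hydride shift from the ring carbon to the oxocarbenium carbon, followed by loss of the C2 proton, would aromatise the five-membered ring to a benzofuran; the arene could also be alkylated by the oxocarbenium ion before the shift. Fallback by known chemistry, giving up the ring expansion: setting out from 29, O-benzylation of the 3-hydroxyl (NaH, BnBr, DMF, 0 °C) should give 3,5,7,3',4'-penta-O-benzylepicatechin F1. Benzylic oxidation (DDQ, 2-ethoxyethanol, CH2Cl2, rt) should give its 4β-(2-ethoxyethoxy) ether F2. Coupling of F2 with 16 (3 equiv, Me3SiOTf, CH2Cl2, −78 °C) comes back to the route at 20.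

2. Step 4. Insertion into the other ortho benzyl ether, aromatic cycloaddition of the carbenoid, or low enantioselectivity would each erode the (2S) cis ester. Fallback without a carbenoid: setting out from 1, oxidative annulation with methyl 3-[3,4-bis(benzyloxy)phenyl]-3-oxopropanoate (FeCl3·6H2O cat., di-tert-butyl peroxide, 1,2-dichloroethane, 100 °C) should give methyl 4,6-bis(benzyloxy)-2-[3,4-bis(benzyloxy)phenyl]-1-benzofuran-3-carboxylate F3. Reduction of the 2,3-double bond with Mg in MeOH should give the racemic trans dihydrobenzofuran ester F4. Chromatography on a chiral stationary phase should give the (2S,3S) trans ester F5. Reduction of F5 (i-Bu2AlH, CH2Cl2, −78 °C) comes back to the route at 13.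

3. Step 14. The electrophile could attack several free positions of the trimer, and the chain could grow beyond the tetramer. Fallback by a two-plus-two union with orthogonal leaving groups: setting out from 26, exchange with phenylmethanethiol (BF3·OEt2, CH2Cl2, −78 °C) should give the 4β-benzylthio ether of the unit 2 gallate F6. Coupling of 30 with F6 (BF3·OEt2, CH2Cl2, −78 °C, which leaves the thioether untouched) should give the unit 1–unit 2 dimer with a 4β-benzylthio group F7. Activation of F7 with AgBF4 (THF, 0 °C) in the presence of 20 comes back to the route at 31.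

Further compounds
F1 | step 7 | 3,5,7,3',4'-penta-O-benzylepicatechin | c1c(OCc9ccccc9)cc(OCc9ccccc9)c2c1O[C@H](c1ccc(OCc9ccccc9)c(OCc9ccccc9)c1)[C@H](OCc9ccccc9)C2
F2 | step 7 | 3,5,7,3',4'-penta-O-benzyl-4β-(2-ethoxyethoxy)epicatechin | c1c(OCc9ccccc9)cc(OCc9ccccc9)c2c1O[C@H](c1ccc(OCc9ccccc9)c(OCc9ccccc9)c1)[C@H](OCc9ccccc9)[C@H]2OCCOCC
F3 | step 4 | methyl 4,6-bis(benzyloxy)-2-[3,4-bis(benzyloxy)phenyl]-1-benzofuran-3-carboxylate | COC(=O)c1c(-c2ccc(OCc9ccccc9)c(OCc9ccccc9)c2)oc2cc(OCc9ccccc9)cc(OCc9ccccc9)c12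
F4 | step 4 | racemic methyl trans-4,6-bis(benzyloxy)-2-[3,4-bis(benzyloxy)phenyl]-2,3-dihydro-1-benzofuran-3-carboxylate | COC(=O)[C@H]1c2c(OCc9ccccc9)cc(OCc9ccccc9)cc2O[C@@H]1c1ccc(OCc9ccccc9)c(OCc9ccccc9)c1.COC(=O)[C@@H]1c2c(OCc9ccccc9)cc(OCc9ccccc9)cc2O[C@H]1c1ccc(OCc9ccccc9)c(OCc9ccccc9)c1
F5 | step 4 | methyl (2S,3S)-4,6-bis(benzyloxy)-2-[3,4-bis(benzyloxy)phenyl]-2,3-dihydro-1-benzofuran-3-carboxylate (trans) | COC(=O)[C@H]1c2c(OCc9ccccc9)cc(OCc9ccccc9)cc2O[C@@H]1c1ccc(OCc9ccccc9)c(OCc9ccccc9)c1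
F6 | step 14 | penta-O-benzyl-4β-(benzylthio)epigallocatechin 3-O-[3,4,5-tris(benzyloxy)benzoate] | c1c(OCc9ccccc9)cc(OCc9ccccc9)c2c1O[C@H](c1cc(OCc9ccccc9)c(OCc9ccccc9)c(OCc9ccccc9)c1)[C@H](OC(=O)c1cc(OCc9ccccc9)c(OCc9ccccc9)c(OCc9ccccc9)c1)[C@H]2SCc9ccccc9
F7 | step 14 | 5,7,3',4'-tetra-O-benzylepicatechin-(4β→8)-penta-O-benzyl-4β-(benzylthio)epigallocatechin 3-O-[3,4,5-tris(benzyloxy)benzoate] | O=C(O[C@@H]1[C@@H](SCc9ccccc9)c2c(OCc9ccccc9)cc(OCc9ccccc9)c([C@H]3c4c(OCc9ccccc9)cc(OCc9ccccc9)cc4O[C@H](c4ccc(OCc9ccccc9)c(OCc9ccccc9)c4)[C@@H]3O)c2O[C@@H]1c1cc(OCc9ccccc9)c(OCc9ccccc9)c(OCc9ccccc9)c1)c1cc(OCc9ccccc9)c(OCc9ccccc9)c(OCc9ccccc9)c1
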